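**Retrosynthetic overview**
- Yezoquinolide ⇒ a 2,6-dialkylphenol that already carries the finished (R)-butenolide. The quinone is revealed last by oxidative dearomatisation of the o-cresol ring.
- (R)-Butenolide ⇒ an achiral 3,5-dialkyl-2-silyloxyfuran. A catalytic enantioselective dearomative protonation at furan C5 sets the only stereocentre.
- Silyloxyfuran ⇒ a C5-lithiated 3-homoprenyl-2-(triisopropylsilyloxy)furan plus the primary allylic bromide of an aryl-geranyl chain.
- Bromide ⇒ o-cresol + geranyl bromide (ortho C-allylation), then E-selective allylic oxidation and bromination. Furan ⇒ 3-bromofuran-2(5H)-one + homoprenylzinc bromide, then O-silylation.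
- No ring is built. The five-membered O-ring is aromatised in step 5 and dearomatised in step 7; the six-membered ring is dearomatised in step 8.

Assumption: the disulfonimide enantiomer is taken to be the one that protonates the Si face of furan C5, which gives 5R, the configuration in the target SMILES. Both enantiomers of the catalyst are equally available.

**Step 1**
Reactants: 1 o-cresol (2-methylphenol); 2 geranyl bromide [(2E)-1-bromo-3,7-dimethylocta-2,6-diene]
Product: 4 2-[(2E)-3,7-dimethylocta-2,6-dien-1-yl]-6-methylphenol, via sodium 2-methylphenolate 3 (not isolated)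
Conditions: NaH (1.0 equiv), toluene, 0 °C; then 2, 0 °C to rt (1 used in excess)
Reagents that add atoms: none
Why: In a non-polar solvent the tight sodium phenolate ion pair is allylated on carbon at its only free ortho position by a cyclic SN2 delivery (ortho C-alkylation of phenolates), and the E-alkene is untouched.

**Step 2**
Reactants: 4 2-[(2E)-3,7-dimethylocta-2,6-dien-1-yl]-6-methylphenol
Product: 5 (2E,6E)-8-(2-hydroxy-3-methylphenyl)-2,6-dimethylocta-2,6-dien-1-ol
Conditions: SeO2 (0.3 equiv), t-BuOOH (2 equiv), salicylic acid (0.1 equiv), CH2Cl2, 0 °C to rt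
Reagents that add atoms: selenium dioxide O=[Se]=O (oxygen carrier); tert-butyl hydroperoxide CC(C)(C)OO (terminal oxygen source)
Why: The catalytic SeO2 allylic oxidation (ene reaction, then [2,3]-sigmatropic shift) picks the most electron-rich and least hindered terminal isopropylidene and oxidises only its E-methyl group, and this closed-shell pathway leaves the hindered phenol alone.

**Step 3**
Reactants: 5 (2E,6E)-8-(2-hydroxy-3-methylphenyl)-2,6-dimethylocta-2,6-dien-1-ol
Product: 6 2-[(2E,6E)-8-bromo-3,7-dimethylocta-2,6-dien-1-yl]-6-methylphenol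
Conditions: CBr4, PPh3, CH2Cl2, −20 to 0 °C; used promptly
Reagents that add atoms: carbon tetrabromide BrC(Br)(Br)Br
Why: In the Appel reaction the primary allylic alkoxyphosphonium ion is displaced by bromide in an SN2 sense without allylic transposition, and the phenol oxygen cannot be substituted.

**Step 4**
Reactants: 7 5-bromo-2-methylpent-2-ene (homoprenyl bromide); 8 3-bromofuran-2(5H)-one
Product: 10 3-(4-methylpent-3-en-1-yl)furan-2(5H)-one, via homoprenylzinc bromide 9 (not isolated)
Conditions: Zn dust, I2 (5 mol%), DMA, 70 °C; then 8, Pd(dppf)Cl2 (3 mol%), THF, rt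
Reagents that add atoms: none
Why: In this Negishi homoallyl–alkenyl coupling, zerovalent palladium inserts into the activated α-bromoenoate C–Br bond, the non-basic alkylzinc transmetalates, and the wide-bite dppf ligand makes reductive elimination faster than β-hydride elimination.

**Step 5**
Reactants: 10 3-(4-methylpent-3-en-1-yl)furan-2(5H)-one
Product: 11 triisopropyl{[3-(4-methylpent-3-en-1-yl)furan-2-yl]oxy}silane
Conditions: TIPSOTf, Et3N, CH2Cl2, 0 °C to rt
Reagents that add atoms: triisopropylsilyl triflate CC(C)[Si](C(C)C)(C(C)C)OS(=O)(=O)C(F)(F)F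
Why: Soft enolisation (silyl triflate plus amine) removes the acidic γ-proton, and O-silylation is driven by formation of the aromatic 2-silyloxyfuran.

**Step 6**
Reactants: 11 triisopropyl{[3-(4-methylpent-3-en-1-yl)furan-2-yl]oxy}silane; 6 2-[(2E,6E)-8-bromo-3,7-dimethylocta-2,6-dien-1-yl]-6-methylphenol
Product: 14 2-[(2E,6E)-3,7-dimethyl-8-{4-(4-methylpent-3-en-1-yl)-5-[(triisopropylsilyl)oxy]furan-2-yl}octa-2,6-dien-1-yl]-6-methylphenol, via 5-lithiofuran 12 (not isolated), via lithium phenolate 13 (not isolated)
Conditions: flask A: 11, s-BuLi, TMEDA, THF, −78 to 0 °C; flask B: 6, n-BuLi (1.0 equiv), THF, −78 °C; B into A at −78 °C, to −20 °C; then H2O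
Reagents that add atoms: none
Why: α-Lithiation of a 3-alkyl-2-(triisopropylsilyloxy)furan occurs at its only free α-position (C5), and the furyllithium displaces the primary allylic bromide by SN2 with retention of the E-geometry, while the phenol is masked as its unreactive hindered lithium salt.

**Step 7 (key step)**
Reactants: 14 2-[(2E,6E)-3,7-dimethyl-8-{4-(4-methylpent-3-en-1-yl)-5-[(triisopropylsilyl)oxy]furan-2-yl}octa-2,6-dien-1-yl]-6-methylphenol
Product: 16 (5R)-5-[(2E,6E)-8-(2-hydroxy-3-methylphenyl)-2,6-dimethylocta-2,6-dien-1-yl]-3-(4-methylpent-3-en-1-yl)furan-2(5H)-one, via silyloxyfuranium ion 15 (not isolated)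
Conditions: 3,3'-bis[3,5-bis(trifluoromethyl)phenyl]-1,1'-binaphthalene-2,2'-disulfonimide (5 mol%, enantiomer chosen for the 5R configuration of 16), MeOH (1.5 equiv), toluene, −40 °C, slow addition of 14
Reagents that add atoms: none
Why: Proposed new method: the 2-silyloxyfuran (a vinylogous silyl ketene acetal) is by far the most basic π-system in 14 and is protonated irreversibly at C5, its site of highest HOMO coefficient, inside the contact ion pair with the chiral disulfonimide anion, so hydrogen reaches the Si face and the 5R centre is set as aromaticity is lost; methanol then strips the silyl group from ion 15 and regenerates the acid, while methanol or the hindered phenol alone are too weakly acidic for a racemic background reaction at −40 °C; the closest known reaction types are the chiral Brønsted acid catalysed enantioselective protonation of silyl enol ethers and bis-silyl ketene acetals with an alcohol as the stoichiometric proton source, and the achiral acid hydrolysis of 5-alkyl-2-silyloxyfurans to butenolides.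

**Step 8**
Reactants: 16 (5R)-5-[(2E,6E)-8-(2-hydroxy-3-methylphenyl)-2,6-dimethylocta-2,6-dien-1-yl]-3-(4-methylpent-3-en-1-yl)furan-2(5H)-one
Product: 17 yezoquinolide, 2-{(2E,6E)-3,7-dimethyl-8-[(2R)-4-(4-methylpent-3-en-1-yl)-5-oxo-2,5-dihydrofuran-2-yl]octa-2,6-dien-1-yl}-6-methylcyclohexa-2,5-diene-1,4-dione
Conditions: (KSO3)2NO (2.5 equiv), KH2PO4 buffer (pH 6–7), acetone/H2O, rt
Reagents that add atoms: potassium nitrosodisulfonate [K+].[K+].[O-]S(=O)(=O)N([O])S(=O)(=O)[O-]
Why: In the Teuber oxidation one nitroxyl radical abstracts the phenolic hydrogen and a second adds at the free para carbon of the 2,6-dialkylphenoxyl radical to give the p-quinone, and the near-neutral buffer spares the alkenes, the lactone and the 5R centre.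

**Compound list**
1 | o-cresol (2-methylphenol) | Cc1ccccc1O | starting material
2 | geranyl bromide | CC(C)=CCC/C(C)=C/CBr | starting material
3 | sodium 2-methylphenolate | Cc1ccccc1[O-].[Na+] | intermediate
4 | 2-[(2E)-3,7-dimethylocta-2,6-dien-1-yl]-6-methylphenol | CC(C)=CCC/C(C)=C/Cc1cccc(C)c1O | intermediate
5 | (2E,6E)-8-(2-hydroxy-3-methylphenyl)-2,6-dimethylocta-2,6-dien-1-ol | OC/C(C)=C/CC/C(C)=C/Cc1cccc(C)c1O | intermediate
6 | 2-[(2E,6E)-8-bromo-3,7-dimethylocta-2,6-dien-1-yl]-6-methylphenol | BrC/C(C)=C/CC/C(C)=C/Cc1cccc(C)c1O | intermediate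
7 | 5-bromo-2-methylpent-2-ene | CC(C)=CCCBr | starting material
8 | 3-bromofuran-2(5H)-one | O=C1OCC=C1Br | starting material
9 | (4-methylpent-3-en-1-yl)zinc bromide | CC(C)=CCC[Zn]Br | intermediate
10 | 3-(4-methylpent-3-en-1-yl)furan-2(5H)-one | CC(C)=CCCC1=CCOC1=O | intermediate
11 | triisopropyl{[3-(4-methylpent-3-en-1-yl)furan-2-yl]oxy}silane | CC(C)=CCCc1ccoc1O[Si](C(C)C)(C(C)C)C(C)C | intermediate
12 | [4-(4-methylpent-3-en-1-yl)-5-(triisopropylsilyloxy)furan-2-yl]lithium | [Li]c1cc(CCC=C(C)C)c(O[Si](C(C)C)(C(C)C)C(C)C)o1 | intermediate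
13 | lithium 2-[(2E,6E)-8-bromo-3,7-dimethylocta-2,6-dien-1-yl]-6-methylphenolate | BrC/C(C)=C/CC/C(C)=C/Cc1cccc(C)c1[O-].[Li+] | intermediate
14 | 2-[(2E,6E)-3,7-dimethyl-8-{4-(4-methylpent-3-en-1-yl)-5-[(triisopropylsilyl)oxy]furan-2-yl}octa-2,6-dien-1-yl]-6-methylphenol | CC(C)=CCCc1cc(C/C(C)=C/CC/C(C)=C/Cc2cccc(C)c2O)oc1O[Si](C(C)C)(C(C)C)C(C)C | intermediate
15 | (5R)-5-substituted 2-(triisopropylsilyloxy)-5H-furan-1-ium ion (cation of the ion pair with the disulfonimide anion) | CC(C)=CCCC1=C[C@@H](C/C(C)=C/CC/C(C)=C/Cc2cccc(C)c2O)[O+]=C1O[Si](C(C)C)(C(C)C)C(C)C | intermediate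
16 | (5R)-5-[(2E,6E)-8-(2-hydroxy-3-methylphenyl)-2,6-dimethylocta-2,6-dien-1-yl]-3-(4-methylpent-3-en-1-yl)furan-2(5H)-one | CC(C)=CCCC1=C[C@@H](C/C(C)=C/CC/C(C)=C/Cc2cccc(C)c2O)OC1=O | intermediate
17 | yezoquinolide | CC(C)=CCCC1=C[C@@H](C/C(C)=C/CC/C(C)=C/CC2=CC(=O)C=C(C)C2=O)OC1=O | target

**Count**
Total steps: 8. Longest linear sequence: 6 (steps 1, 2, 3, 6, 7, 8). Steps 4 and 5 run in parallel.

**Three steps most likely to fail**

Step 7. The level of enantioselectivity is unknown, competing C3 protonation is possible, and the free phenol is a bystander proton source. The fallback sets out from 14 and comes back at 16.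
- The silyl group is cleaved with TBAF/AcOH in THF at −78 °C. The free furanolate is then protonated kinetically at C3, giving the non-aromatic β,γ-unsaturated lactone 5-[(2E,6E)-8-(2-hydroxy-3-methylphenyl)-2,6-dimethylocta-2,6-dien-1-yl]-3-(4-methylpent-3-en-1-yl)furan-2(3H)-one F1.
- The double bond is then moved into conjugation with a bifunctional 6'-hydroxy cinchona alkaloid catalyst (10 mol%, CH2Cl2, −20 °C). This is the known enantioselective 1,3-proton-transfer isomerisation of α,γ-dialkyl β,γ-butenolides.
- The quinine- or quinidine-derived pseudoenantiomer that gives 5R is chosen, which delivers 16. Any C3-protonated by-product from step 7 is the same lactone and can be fed into this isomerisation.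

Step 2. The unprotected, oxidisable phenol may not survive the peroxide/SeO2 medium, and the internal alkene may compete. The fallback sets out from 4 and comes back at 5.
- The terminal isopropylidene is exchanged by olefin cross-metathesis with methacrolein (second-generation Hoveyda–Grubbs catalyst, CH2Cl2, 40 °C). This tolerates free phenols and prefers the least hindered trisubstituted alkene, giving (2E,6E)-8-(2-hydroxy-3-methylphenyl)-2,6-dimethylocta-2,6-dienal F2.
- Luche 1,2-reduction (NaBH4, CeCl3·7H2O, MeOH, 0 °C) then gives 5.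

Step 6. The hard, basic furyllithium may deprotonate doubly activated CH2 groups, undergo halogen–metal exchange, or give SN2' products, and handling 13 is delicate. The fallback sets out from 11 (through 12) and comes back at 14.
- Compound 12 is quenched with Bu3SnCl to give the isolable, neutral tributyl[4-(4-methylpent-3-en-1-yl)-5-(triisopropylsilyloxy)furan-2-yl]stannane F3.
- F3 is joined to the unprotected bromide 6 by a Stille allyl–furyl cross-coupling (Pd2(dba)3, AsPh3, THF, rt to 50 °C). A π-allylpalladium intermediate couples at its less hindered CH2 terminus, so neither a strong base nor pre-deprotonation of the phenol is needed.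

**Further compounds**
F1 | step 7 | 5-[(2E,6E)-8-(2-hydroxy-3-methylphenyl)-2,6-dimethylocta-2,6-dien-1-yl]-3-(4-methylpent-3-en-1-yl)furan-2(3H)-one (racemic at C3) | CC(C)=CCCC1C=C(C/C(C)=C/CC/C(C)=C/Cc2cccc(C)c2O)OC1=O
F2 | step 2 | (2E,6E)-8-(2-hydroxy-3-methylphenyl)-2,6-dimethylocta-2,6-dienal | O=C/C(C)=C/CC/C(C)=C/Cc1cccc(C)c1O
F3 | step 6 | tributyl[4-(4-methylpent-3-en-1-yl)-5-(triisopropylsilyloxy)furan-2-yl]stannane | CCCC[Sn](CCCC)(CCCC)c1cc(CCC=C(C)C)c(O[Si](C(C)C)(C(C)C)C(C)C)o1
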